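The runs were computed for substances that don't exist, and the scatter is random.

A small charge of G, 0.118 M against 0.079 M of Q, has to last 4.0 d, so what I need is what each lost Q costs in G.

in all of them: Q 0.079 M; G 0.118 M

|  | remark | time |
|---|---|---|
| theta | the very flask that is asked about, followed so far |  |
| flask |  | 4.0 d |

theta run (percent of the Q charged)

| time / h | Q / % | X / % |
|---|---|---|
| 6.00 | 71.8 | 3.8 |
| 12.0 | 54.5 | 3.2 |
| 15.0 | 49.4 | 2.4 |
| 25.0 | 35.2 | 1.3 |
| 30.0 | 30.1 | 0.2 |

(scatter of a reading: 0.5 percentage points)

* amount of Q at 4.0 d, in percent of the Q charged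
* amount of X at 4.0 d, in percent of the Q charged
* amount of J at 4.0 d, in percent of the Q charged
* amount of E at 4.0 d, in percent of the Q charged

- a reading or a percentage of J counts all its forms, free or not

I take the clocks in turn. X comes first: at 6.00 h it stands at 3.8% while Q falls by 0.0552 /h of itself, so if X is made as fast as Q is lost, its half-life is near 0.664 h.

Q is slower, with a half-life of 12.6 h up to the first reading. Between 15.0 h and 30.0 h its rate drops to 0.0330 /h. I assume this rate follows [G], so the slowing measures the G spent. The two stretches have mean losses of Q of 14.1% and 60.2%, which reads as a price of 1.16, the G spent per Q lost. That is less than two, so I take it that a second G is not the usual way out of X.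

The asked time is longer than the half-life of Q. The first stretch gives a rate constant of 0.525 /M/h. At this price I reckon the charge of G stands 0.0265 M above what the whole of Q costs. Integrating gives me Q at 7.41%, G at 28.2% of its charge, and X near 0.124%. The G beyond one per Q lost comes to 14.7% of the Q charged, and I put J and E together below that.

The forecast says Q 27%, X 0.3%, J 69.5% and E 3.2%, holding that “each Q lost costs about two G”, which differs from my price.

The flask gives Q 8.34%, X 0.147%, J 3.93% and E 1.95%.

    Q + G → X (k = 1.48 × 10⁻⁴ /M/s)
    G + X → J (k = 4.22 × 10⁻⁴ /M/s)
    G + J → E (k = 8.50 × 10⁻⁵ /M/s)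
    G + E → D (k = 2.05 × 10⁻⁴ /M/s)
    X → L (k = 2.26 × 10⁻⁴ /s)
    Z ⇌ J, rate k6*(cs6 - [J]) while solid is left; crystals form when [J] > cs6 (solubility = 0.0570 M, k = 0.00152 /s)

The loss of X to L, which takes no G, is the largest single effect on J: with that step taken away, J at 4.00 d stands at 41.3% instead of 3.93%. The half-life of X by that loss is 0.85 h, shorter than the 0.16 d by G + X with G as charged. Up to 4.0 d this flask has spent 1.25 G per Q lost. In the neighbour with 0.32 M of Q, my price lets the same G bring Q down to 68.2%; there, at 4.0 d, G, the limiting reagent, stands at 0% and Q at 66.3%.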